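## The problem

The target 22 is a resveratrol trimer in which two 2,3-diaryl-2,3-dihydrobenzofurans are joined by a single bond from C3 of ring A (the ring whose C6 bears the (E)-4-hydroxystyryl group) to C6 of ring B, whose own C3 carries a 3,5-dihydroxyphenyl group; each ring has a free hydroxyl at C4 and a 4-hydroxyphenyl group at C2. There are four stereocentres, 2S,3S in each ring, so both rings are 2,3-trans. Within one ring C3 can dictate C2, because C2 is a benzylic ether carbon with a para-oxygenated aryl group and can be equilibrated to the trans arrangement. The two rings, however, are insulated from each other by the benzo ring of B, so their mutual relation must come from a reagent and not from the substrate. Seven phenols, an electron-rich stilbene and two ionisable benzylic C2–O bonds rule out oxidants, hot protic acid and hydrogenolysis once they are all free, so the phenols must stay masked to the end and the stilbene must come late. The key step rests on the fact that C2 of each ring bears O1 and a 4-oxygenated phenyl, so that each C2–H is the benzylic C–H of a 4-methoxybenzyl ether on the oxygen ortho to C3a. C3 of each ring is a diarylmethine carbon, the carbon of a diaryl carbene. C3a of each ring lies between two oxygenated carbons (C7a and C4), so both ortho oxygens can carry the same benzyl group and the carbene has no regiochemical choice.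

## Retrosynthesis

**22 from 21.** Only the seven O–CH3 bonds are cut. Methyl ethers are the one phenol protection that survives organolithiums, hot hydrazine, MnO2, rhodium carbenes and acid alike, and the 4-methoxyphenyl pattern is what the key step produces anyway. The forward reaction (BBr3) must cleave seven ethers without harming the stilbene or the trans rings.

**21 from 19 and 20.** The stilbene C=C is cut to aldehyde 19 and diethyl 4-methoxybenzylphosphonate 20. Carrying the styryl group through the route is rejected: it would not survive the acid step and is not innocent towards carbenes. A cut at the aryl–vinyl bond would need an aryl halide on ring A, which clashes with the organolithium chemistry used earlier. Aldehyde 19 comes from alcohol 18 by oxidation, 18 from silyl ether 17 by desilylation, and 17 from bis(phenol) 16 by methylation. The olefination must be E-selective and must not deprotonate C3–H.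

**16 from 15.** No skeletal bond is cut. Both C2 centres are inverted and the two spare 4-methoxybenzyl (PMB) ethers are removed. The insertion is expected to give 2,3-cis rings kinetically, so the C2 centres are corrected afterwards by acid equilibration. The forward reaction must ionise C2–O reversibly and leave C3 alone.

**15 from 13 through 14 (key disconnection).** The C2–C3 bond is cut in both rings. A cut at O1–C2 or at C3–C3a would leave each C3 to be set separately and the rings to be made one after the other. This cut removes both rings and all four stereocentres at once. The precursor is the achiral bis(hydrazone) 13, oxidised in the flask to bis(diazo) compound 14. The forward reaction is a double enantioselective 1,5 C–H insertion in which the catalyst sets each C3 independently.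

**13 from 12, 12 from 11.** The two C=N bonds are cut to bis(benzophenone) 12, and 12 is the oxidation product of diol 11. The condensation must overcome two ortho substituents at each carbonyl.

**11 from 8 and 9 (through 10); 8 from 5 (through 7) and 6.** The two bonds between a carbinol carbon and an aryl carbon flanked by two oxygens are cut. These are the carbons that bear bromine in a 2-bromoresorcinol, so bromine–lithium exchange gives each nucleophile regiospecifically. Directed ortho-metalation of bis(methoxymethyl) ethers would reach the same bonds. It would, however, require a later exchange to PMB ethers on a hindered bis(ketone), and the second metalation would have to be regioselective on a carbinol dianion. With bromides, the PMB groups needed for the key step are in place from the first step. The exchange must outrun deprotonation of the benzylic ether CH2 groups, and aryllithium 7 must add to aldehyde 6 faster than it exchanges with the bromide of 6. 3,5-Dimethoxybenzaldehyde 9 is commercial.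

**5 and 6 from 4; 4 from 3; 3 from 1 and 2.** Both resorcinol units come from one alcohol 4: silylation gives ring A unit 5 and oxidation gives ring B unit 6. Alcohol 4 comes from ester 3 by reduction. Ester 3 comes from commercial methyl 4-bromo-3,5-dihydroxybenzoate 1 by alkylation of both phenols, which consumes two equivalents of 4-methoxybenzyl chloride 2.

## Roads not taken

Alternative 1: Biomimetic oxidative cross-coupling. The cut is at C3–C3a and O1–C2 of ring B. FeCl3·6H2O would oxidise resveratrol A2 to its phenoxyl radical in the presence of the stilbene-O-acetylated dimer A3. The alkene carbon of the radical that lies next to its resorcinol ring would bond to the carbon between the two hydroxyls of the resorcinol ring of A3, and the resulting quinone methide would be closed by the neighbouring phenol to give the target mono-acetate A1.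

- Merits: this road is much shorter than the chosen one from A3 and needs almost no protecting groups. In step count it is clearly the better plan.
- Weak points: A2 has several radical coupling sites and prefers to dimerise with itself. Attack at the carbon between two hydroxyls is not the usual outcome. A3 must first be obtained as a single enantiomer. The new ring would form with no control relative to the existing one.
- Comparison: the chosen plan is longer, but the site of every C–C bond is fixed by a bromine atom and every stereocentre by a catalyst or by thermodynamics.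

Alternative 2: Stobbe benzannulation. The cut is at C4–C3a of ring B. The Stobbe half-ester A5, made from dihydrofuran carbaldehyde A6 and a succinic diester, would be heated with Ac2O/NaOAc. The dienylketene formed would cyclise onto the enol-ether β-carbon to give ethyl 4-acetoxy dihydrobenzofuran-6-carboxylate A4.

- Merits: the C4 oxygen and the C6 carbon substituent arrive with unambiguous regiochemistry, and the trans diaryl unit is carried in unchanged, so no epimerisation is needed. In these respects it is as good as or better than the chosen plan.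
- Weak points: one pass builds one benzo ring only, so ring A needs a second, different construction. A6 is an acid-sensitive cyclic enol ether whose enantioselective preparation is a problem of its own. The C3–H of A5 is allylic and benzylic and may epimerise in hot acetate.
- Comparison: the chosen plan needs a corrective epimerisation, but it sets all four stereocentres on an achiral, robust precursor in one operation.

Alternative 3: Flavanone ring contraction. The cut is at C3–C3a. PhI(OAc)2 (trivalent iodine) with HC(OMe)3 and H2SO4 would attack the enol ether of the (2S)-flavanone A8 at C3. The benzo ring carbon would migrate from C4 to C3 as iodobenzene leaves, giving the trans methyl ester A7.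

- Merits: the trans relation is obtained directly, absolute configuration comes from one flavanone centre, and the C6 bromide is a ready coupling handle. It is better than the chosen plan in giving the trans ring without correction.
- Weak points: C3 emerges with a carboxylate where the target has an aryl group. Replacing it by decarboxylative arylation must be done twice, relies on C2 for the C3 configuration, and joins the two rings at a hindered secondary centre. The route is linear.
- Comparison: the chosen plan makes the aryl–C3 bonds by plain carbonyl additions before any stereocentre exists.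

Key step: step 9

Assumption: Rh2(S-PTAD)4 is taken to deliver the 3S configuration at both carbene carbons by analogy with single insertions of this type; if the sense on this substrate is opposite, Rh2(R-PTAD)4 is used and nothing else changes.

## Route

Step 1
Reactants: 1 methyl 4-bromo-3,5-dihydroxybenzoate; 2 4-methoxybenzyl chloride
Product: 3 methyl 4-bromo-3,5-bis[(4-methoxybenzyl)oxy]benzoate
Conditions: 2 (2.3 equiv), K2CO3, DMF, 60 °C
Reagents that add atoms: 4-methoxybenzyl chloride (the second equivalent of 2), COc1ccc(CCl)cc1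
Why: Twofold Williamson ether synthesis in which each phenoxide takes up one molecule of 2, so two molecules of 2 are incorporated. The PMB groups are installed at the outset because each later serves as a C–H donor in the key step, and ester and aryl bromide are inert to K2CO3.

Step 2
Reactants: 3 methyl 4-bromo-3,5-bis[(4-methoxybenzyl)oxy]benzoate
Product: 4 {4-bromo-3,5-bis[(4-methoxybenzyl)oxy]phenyl}methanol
Conditions: i-Bu2AlH, CH2Cl2, −78 → 0 °C; aq. KNaC4H4O6 (potassium sodium tartrate)
Reagents that add atoms: none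
Why: Hydride reduction of the ester to the primary alcohol; the aryl bromide and benzyl ethers are not touched at low temperature.

Step 3
Reactants: 4 {4-bromo-3,5-bis[(4-methoxybenzyl)oxy]phenyl}methanol
Product: 5 ({4-bromo-3,5-bis[(4-methoxybenzyl)oxy]benzyl}oxy)triisopropylsilane
Conditions: i-Pr3SiCl, imidazole, DMF, rt
Reagents that add atoms: triisopropylsilyl chloride, CC(C)[Si](Cl)(C(C)C)C(C)C
Why: Silylation of the primary alcohol; the bulky silyl ether withstands n-BuLi, hydrazine, MnO2 and brief anhydrous acid, and its size disfavours silyl migration to carbon.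

Step 4
Reactants: 4 {4-bromo-3,5-bis[(4-methoxybenzyl)oxy]phenyl}methanol
Product: 6 4-bromo-3,5-bis[(4-methoxybenzyl)oxy]benzaldehyde
Conditions: MnO2, CH2Cl2, rt
Reagents that add atoms: none
Why: Heterogeneous benzylic alcohol oxidation that stops at the aldehyde; it turns the common intermediate into the electrophilic ring B unit.

Step 5
Reactants: 5 ({4-bromo-3,5-bis[(4-methoxybenzyl)oxy]benzyl}oxy)triisopropylsilane; 6 4-bromo-3,5-bis[(4-methoxybenzyl)oxy]benzaldehyde
Product: 8 {4-bromo-3,5-bis[(4-methoxybenzyl)oxy]phenyl}{2,6-bis[(4-methoxybenzyl)oxy]-4-{[(triisopropylsilyl)oxy]methyl}phenyl}methanol (racemic), via aryllithium 7 (not isolated)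
Conditions: n-BuLi, THF, −78 °C; then 6, −78 → −20 °C; NH4Cl aq.
Reagents that add atoms: none
Why: Bromine–lithium exchange at −78 °C is faster than deprotonation of the benzylic ether CH2 groups, so no Wittig rearrangement intervenes and the 2,6-dialkoxyaryllithium forms regiospecifically. Its 1,2-addition to the aldehyde outruns exchange with the aryl bromide of 6; the carbinol centre is racemic and is removed in step 7.

Step 6
Reactants: 8 {4-bromo-3,5-bis[(4-methoxybenzyl)oxy]phenyl}{2,6-bis[(4-methoxybenzyl)oxy]-4-{[(triisopropylsilyl)oxy]methyl}phenyl}methanol; 9 3,5-dimethoxybenzaldehyde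
Product: 11 (3,5-dimethoxyphenyl){4-[hydroxy(2,6-bis[(4-methoxybenzyl)oxy]-4-{[(triisopropylsilyl)oxy]methyl}phenyl)methyl]-2,6-bis[(4-methoxybenzyl)oxy]phenyl}methanol (mixture of diastereomers), via dilithio alkoxide 10 (not isolated)
Conditions: n-BuLi (2.2 equiv), THF, −78 °C; then 9, −78 → 0 °C; NH4Cl aq.
Reagents that add atoms: none
Why: The first equivalent of n-BuLi forms the lithium alkoxide and the second exchanges the bromide flanked by two ether oxygens; the aryllithium then adds to the aldehyde. Both carbinol centres are stereochemically irrelevant because they are oxidised next.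

Step 7
Reactants: 11 diol (mixture of diastereomers)
Product: 12 {4-(3,5-dimethoxybenzoyl)-3,5-bis[(4-methoxybenzyl)oxy]phenyl}{2,6-bis[(4-methoxybenzyl)oxy]-4-{[(triisopropylsilyl)oxy]methyl}phenyl}methanone
Conditions: Dess–Martin periodinane, pyridine, CH2Cl2, 0 °C → rt
Reagents that add atoms: none
Why: Dess–Martin oxidation of two doubly benzylic secondary alcohols; pyridine buffering prevents acid ionisation of the electron-rich benzhydrols and leaves PMB and silyl ethers intact.

Step 8
Reactants: 12 bis(benzophenone)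
Product: 13 bis(hydrazone) of 12 (C=N geometry immaterial)
Conditions: N2H4·H2O (excess), AcOH (cat.), n-BuOH, 110 °C
Reagents that add atoms: hydrazine (used as the hydrate), NN
Why: Hydrazone condensation, one molecule of hydrazine per carbonyl; each carbonyl has one unhindered aryl flank, and excess hydrazine with acid catalysis at elevated temperature drives addition to the ortho,ortho'-disubstituted ketones and suppresses azine formation. Both C=N isomers give the same diazo compound.

Step 9
Reactants: 13 bis(hydrazone)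
Product: 15 (2R,3S)-3-[(2R,3S)-3-(3,5-dimethoxyphenyl)-4-[(4-methoxybenzyl)oxy]-2-(4-methoxyphenyl)-2,3-dihydrobenzofuran-6-yl]-4-[(4-methoxybenzyl)oxy]-2-(4-methoxyphenyl)-6-{[(triisopropylsilyl)oxy]methyl}-2,3-dihydrobenzofuran (both rings 2,3-cis), via bis(diazo) compound 14 (not isolated)
Conditions: MnO2, CH2Cl2, rt; filter (Celite); Rh2(S-PTAD)4 (2 mol %), CH2Cl2, 0 °C
Reagents that add atoms: none
Why: MnO2 dehydrogenates both hydrazones to diaryldiazomethanes, and Rh2(S-PTAD)4 (dirhodium tetrakis[(S)-(1-adamantyl)phthalimidoacetate], a dimer of divalent rhodium) expels N2 from each to give a rhodium carbene flanked by two aryl groups. Each carbene inserts into the benzylic C–H of an ortho PMB ether through a concerted, asynchronous three-centre transition state with hydride-transfer character, forming C2–C3; the closest known reaction is the enantioselective intramolecular C–H insertion of diaryl rhodium carbenes into benzyl aryl ethers to give 2,3-diaryl-2,3-dihydrobenzofurans, here run at two sites of one molecule. Ring A and ring B each close as a five-membered ring by 1,5-insertion, the carbene carbon becoming C3 and the ether CH becoming C2. C3 of ring A and C3 of ring B are set by the chiral carboxylate ligands, which select the face of each carbene (3S); C2 of each ring is set relative to its C3 in the insertion transition state, which is expected to place the C2 aryl cis to the C3 aryl (2R) and is corrected in step 10. Site selectivity is secured by the substrate: only the ortho ethers offer a C–H in 1,5 relation, the two ortho PMB groups on each carbene-bearing ring are equivalent so either gives the same ring, and the PMB groups of the neighbouring ring are meta to the carbene and cannot be reached. The two sites are separated by the benzo ring of B, so each insertion is under catalyst control and a lapse at one site gives a separable diastereomer, not the enantiomer. Diaryl carbenes are attenuated electrophiles that leave the methoxyarenes and the silyl ether alone, and the two ortho substituents shield each diazo carbon against azine formation.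

Step 10
Reactants: 15 bis(cis-dihydrobenzofuran)
Product: 16 (2S,3S)-3-[(2S,3S)-3-(3,5-dimethoxyphenyl)-4-hydroxy-2-(4-methoxyphenyl)-2,3-dihydrobenzofuran-6-yl]-2-(4-methoxyphenyl)-6-{[(triisopropylsilyl)oxy]methyl}-2,3-dihydrobenzofuran-4-ol (both rings 2,3-trans)
Conditions: CF3CO2H/CH2Cl2 (1:4), anisole (excess), 0 °C → rt
Reagents that add atoms: none
Why: Acid-mediated epimerisation: heterolysis of each C2–O bond gives a 4-methoxybenzylic cation that recloses on the phenol oxygen to the more stable 2,3-trans ring, while C3 has no leaving group and keeps the configuration set by the catalyst. The same acid cleaves the two spare PMB ethers, whose cations are trapped by anisole; since both oxygens ortho to C3a are then equivalent phenols, reclosure on either gives the same compound.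

Step 11
Reactants: 16 bis(phenol)
Product: 17 (2S,3S)-3-[(2S,3S)-3-(3,5-dimethoxyphenyl)-4-methoxy-2-(4-methoxyphenyl)-2,3-dihydrobenzofuran-6-yl]-4-methoxy-2-(4-methoxyphenyl)-6-{[(triisopropylsilyl)oxy]methyl}-2,3-dihydrobenzofuran
Conditions: MeI (excess), K2CO3, acetone, 50 °C
Reagents that add atoms: iodomethane, CI
Why: Williamson O-methylation of the two phenols, one molecule of iodomethane each; it masks them for the oxidation and olefination and adds only ethers of the kind the last step removes anyway.

Step 12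
Reactants: 17 silyl ether
Product: 18 {(2S,3S)-3-[(2S,3S)-3-(3,5-dimethoxyphenyl)-4-methoxy-2-(4-methoxyphenyl)-2,3-dihydrobenzofuran-6-yl]-4-methoxy-2-(4-methoxyphenyl)-2,3-dihydrobenzofuran-6-yl}methanol
Conditions: n-Bu4NF, THF, 0 °C → rt; NH4Cl aq.
Reagents that add atoms: none
Why: Fluoride-induced desilylation driven by the Si–F bond; every other group is an ether that is stable to fluoride.

Step 13
Reactants: 18 benzylic alcohol
Product: 19 (2S,3S)-3-[(2S,3S)-3-(3,5-dimethoxyphenyl)-4-methoxy-2-(4-methoxyphenyl)-2,3-dihydrobenzofuran-6-yl]-4-methoxy-2-(4-methoxyphenyl)-2,3-dihydrobenzofuran-6-carbaldehyde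
Conditions: Dess–Martin periodinane, pyridine, CH2Cl2, rt
Reagents that add atoms: none
Why: Dess–Martin oxidation of the primary benzylic alcohol stops at the aldehyde; the benzylic C2–H and C3–H bonds are not attacked.

Step 14
Reactants: 19 aldehyde; 20 diethyl 4-methoxybenzylphosphonate
Product: 21 (2S,3S)-3-[(2S,3S)-3-(3,5-dimethoxyphenyl)-4-methoxy-2-(4-methoxyphenyl)-2,3-dihydrobenzofuran-6-yl]-4-methoxy-2-(4-methoxyphenyl)-6-[(E)-4-methoxystyryl]-2,3-dihydrobenzofuran
Conditions: KOtBu, THF, 0 °C → rt
Reagents that add atoms: none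
Why: Horner–Wadsworth–Emmons olefination; the aryl-stabilised phosphonate anion adds reversibly and eliminates through the anti pathway to give the (E)-stilbene. The anion is too weak a base at this temperature to deprotonate C3–H.

Step 15
Reactants: 21 heptamethyl ether
Product: 22 (2S,3S)-3-[(2S,3S)-3-(3,5-dihydroxyphenyl)-4-hydroxy-2-(4-hydroxyphenyl)-2,3-dihydrobenzofuran-6-yl]-2-(4-hydroxyphenyl)-6-[(E)-4-hydroxystyryl]-2,3-dihydrobenzofuran-4-ol
Conditions: BBr3, CH2Cl2, −78 °C → rt; then H2O
Reagents that add atoms: none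
Why: Lewis acid cleavage of aryl methyl ethers (boron complexation, then bromide attack at methyl), with hydrolysis releasing the seven phenols. Any reversible ionisation at C2 returns the trans ring, and the styryl group at C6 is too far from the C3 aryl groups for an intramolecular Friedel–Crafts cyclisation.

## Compound list

1 | methyl 4-bromo-3,5-dihydroxybenzoate | COC(=O)c1cc(O)c(Br)c(O)c1 | starting material
2 | 4-methoxybenzyl chloride | COc1ccc(CCl)cc1 | starting material
3 | methyl 4-bromo-3,5-bis[(4-methoxybenzyl)oxy]benzoate | COC(=O)c1cc(OCc2ccc(OC)cc2)c(Br)c(OCc2ccc(OC)cc2)c1 | intermediate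
4 | {4-bromo-3,5-bis[(4-methoxybenzyl)oxy]phenyl}methanol | OCc1cc(OCc2ccc(OC)cc2)c(Br)c(OCc2ccc(OC)cc2)c1 | intermediate
5 | ({4-bromo-3,5-bis[(4-methoxybenzyl)oxy]benzyl}oxy)triisopropylsilane | CC(C)[Si](C(C)C)(C(C)C)OCc1cc(OCc2ccc(OC)cc2)c(Br)c(OCc2ccc(OC)cc2)c1 | intermediate
6 | 4-bromo-3,5-bis[(4-methoxybenzyl)oxy]benzaldehyde | O=Cc1cc(OCc2ccc(OC)cc2)c(Br)c(OCc2ccc(OC)cc2)c1 | intermediate
7 | aryllithium from 5 (lithium in place of bromine) | CC(C)[Si](C(C)C)(C(C)C)OCc1cc(OCc2ccc(OC)cc2)c([Li])c(OCc2ccc(OC)cc2)c1 | intermediate (not isolated)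
8 | {4-bromo-3,5-bis[(4-methoxybenzyl)oxy]phenyl}{2,6-bis[(4-methoxybenzyl)oxy]-4-{[(triisopropylsilyl)oxy]methyl}phenyl}methanol (racemic) | CC(C)[Si](C(C)C)(C(C)C)OCc1cc(OCc2ccc(OC)cc2)c(C(O)c2cc(OCc3ccc(OC)cc3)c(Br)c(OCc3ccc(OC)cc3)c2)c(OCc2ccc(OC)cc2)c1 | intermediate
9 | 3,5-dimethoxybenzaldehyde | COc1cc(C=O)cc(OC)c1 | starting material
10 | dilithio alkoxide from 8 (O–Li and aryl–Li in place of O–H and aryl–Br) | CC(C)[Si](C(C)C)(C(C)C)OCc1cc(OCc2ccc(OC)cc2)c(C(O[Li])c2cc(OCc3ccc(OC)cc3)c([Li])c(OCc3ccc(OC)cc3)c2)c(OCc2ccc(OC)cc2)c1 | intermediate (not isolated)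
11 | (3,5-dimethoxyphenyl){4-[hydroxy(2,6-bis[(4-methoxybenzyl)oxy]-4-{[(triisopropylsilyl)oxy]methyl}phenyl)methyl]-2,6-bis[(4-methoxybenzyl)oxy]phenyl}methanol (mixture of diastereomers) | CC(C)[Si](C(C)C)(C(C)C)OCc1cc(OCc2ccc(OC)cc2)c(C(O)c2cc(OCc3ccc(OC)cc3)c(C(O)c3cc(OC)cc(OC)c3)c(OCc3ccc(OC)cc3)c2)c(OCc2ccc(OC)cc2)c1 | intermediate
12 | {4-(3,5-dimethoxybenzoyl)-3,5-bis[(4-methoxybenzyl)oxy]phenyl}{2,6-bis[(4-methoxybenzyl)oxy]-4-{[(triisopropylsilyl)oxy]methyl}phenyl}methanone | CC(C)[Si](C(C)C)(C(C)C)OCc1cc(OCc2ccc(OC)cc2)c(C(=O)c2cc(OCc3ccc(OC)cc3)c(C(=O)c3cc(OC)cc(OC)c3)c(OCc3ccc(OC)cc3)c2)c(OCc2ccc(OC)cc2)c1 | intermediate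
13 | bis(hydrazone) of 12 (both C=O replaced by C=N–NH2) | CC(C)[Si](C(C)C)(C(C)C)OCc1cc(OCc2ccc(OC)cc2)c(C(=NN)c2cc(OCc3ccc(OC)cc3)c(C(=NN)c3cc(OC)cc(OC)c3)c(OCc3ccc(OC)cc3)c2)c(OCc2ccc(OC)cc2)c1 | intermediate
14 | bis(diazo) compound (both C=N–NH2 replaced by C=N2) | CC(C)[Si](C(C)C)(C(C)C)OCc1cc(OCc2ccc(OC)cc2)c(C(=[N+]=[N-])c2cc(OCc3ccc(OC)cc3)c(C(=[N+]=[N-])c3cc(OC)cc(OC)c3)c(OCc3ccc(OC)cc3)c2)c(OCc2ccc(OC)cc2)c1 | intermediate (not isolated)
15 | (2R,3S)-3-[(2R,3S)-3-(3,5-dimethoxyphenyl)-4-[(4-methoxybenzyl)oxy]-2-(4-methoxyphenyl)-2,3-dihydrobenzofuran-6-yl]-4-[(4-methoxybenzyl)oxy]-2-(4-methoxyphenyl)-6-{[(triisopropylsilyl)oxy]methyl}-2,3-dihydrobenzofuran (both rings cis) | CC(C)[Si](C(C)C)(C(C)C)OCc1cc(OCc2ccc(OC)cc2)c2c(c1)O[C@@H](c1ccc(OC)cc1)[C@H]2c1cc(OCc2ccc(OC)cc2)c2c(c1)O[C@@H](c1ccc(OC)cc1)[C@H]2c1cc(OC)cc(OC)c1 | intermediate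
16 | (2S,3S)-3-[(2S,3S)-3-(3,5-dimethoxyphenyl)-4-hydroxy-2-(4-methoxyphenyl)-2,3-dihydrobenzofuran-6-yl]-2-(4-methoxyphenyl)-6-{[(triisopropylsilyl)oxy]methyl}-2,3-dihydrobenzofuran-4-ol (both rings trans) | CC(C)[Si](C(C)C)(C(C)C)OCc1cc(O)c2c(c1)O[C@H](c1ccc(OC)cc1)[C@H]2c1cc(O)c2c(c1)O[C@H](c1ccc(OC)cc1)[C@H]2c1cc(OC)cc(OC)c1 | intermediate
17 | (2S,3S)-3-[(2S,3S)-3-(3,5-dimethoxyphenyl)-4-methoxy-2-(4-methoxyphenyl)-2,3-dihydrobenzofuran-6-yl]-4-methoxy-2-(4-methoxyphenyl)-6-{[(triisopropylsilyl)oxy]methyl}-2,3-dihydrobenzofuran | CC(C)[Si](C(C)C)(C(C)C)OCc1cc(OC)c2c(c1)O[C@H](c1ccc(OC)cc1)[C@H]2c1cc(OC)c2c(c1)O[C@H](c1ccc(OC)cc1)[C@H]2c1cc(OC)cc(OC)c1 | intermediate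
18 | {(2S,3S)-3-[(2S,3S)-3-(3,5-dimethoxyphenyl)-4-methoxy-2-(4-methoxyphenyl)-2,3-dihydrobenzofuran-6-yl]-4-methoxy-2-(4-methoxyphenyl)-2,3-dihydrobenzofuran-6-yl}methanol | OCc1cc(OC)c2c(c1)O[C@H](c1ccc(OC)cc1)[C@H]2c1cc(OC)c2c(c1)O[C@H](c1ccc(OC)cc1)[C@H]2c1cc(OC)cc(OC)c1 | intermediate
19 | (2S,3S)-3-[(2S,3S)-3-(3,5-dimethoxyphenyl)-4-methoxy-2-(4-methoxyphenyl)-2,3-dihydrobenzofuran-6-yl]-4-methoxy-2-(4-methoxyphenyl)-2,3-dihydrobenzofuran-6-carbaldehyde | O=Cc1cc(OC)c2c(c1)O[C@H](c1ccc(OC)cc1)[C@H]2c1cc(OC)c2c(c1)O[C@H](c1ccc(OC)cc1)[C@H]2c1cc(OC)cc(OC)c1 | intermediate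
20 | diethyl 4-methoxybenzylphosphonate | CCOP(=O)(Cc1ccc(OC)cc1)OCC | starting material
21 | (2S,3S)-3-[(2S,3S)-3-(3,5-dimethoxyphenyl)-4-methoxy-2-(4-methoxyphenyl)-2,3-dihydrobenzofuran-6-yl]-4-methoxy-2-(4-methoxyphenyl)-6-[(E)-4-methoxystyryl]-2,3-dihydrobenzofuran | COc1ccc(/C=C/c2cc(OC)c3c(c2)O[C@H](c2ccc(OC)cc2)[C@H]3c2cc(OC)c3c(c2)O[C@H](c2ccc(OC)cc2)[C@H]3c2cc(OC)cc(OC)c2)cc1 | intermediate
22 | (2S,3S)-3-[(2S,3S)-3-(3,5-dihydroxyphenyl)-4-hydroxy-2-(4-hydroxyphenyl)-2,3-dihydrobenzofuran-6-yl]-2-(4-hydroxyphenyl)-6-[(E)-4-hydroxystyryl]-2,3-dihydrobenzofuran-4-ol | Oc1ccc(/C=C/c2cc(O)c3c(c2)O[C@H](c2ccc(O)cc2)[C@H]3c2cc(O)c3c(c2)O[C@H](c2ccc(O)cc2)[C@H]3c2cc(O)cc(O)c2)cc1 | target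

## Step count and risks

Total: 15 steps. Longest linear sequence: 14 steps (1 → 3 → 4 → 5 → 8 → 11 → 12 → 13 → 15 → 16 → 17 → 18 → 19 → 21 → 22); step 4 is a one-step branch from 4.

**Step 9 (key step).** The most likely failure is loss of nitrogen outside the chiral pocket (thermally or on the oxide surface) and intermolecular azine formation. Both are favoured when two electron-rich diazo groups sit in one molecule. A lapse of face selectivity at either site also diverts material into diastereomers.

The fallback runs the two insertions one at a time, each being exactly the known single reaction. It sets out from 8 and returns at 15. Dess–Martin oxidation of 8 should give the bromo ketone F1, hydrazine the bromo hydrazone F2, and MnO2 the bromo diazo compound F3. Rh2(S-PTAD)4 should convert F3 into the ring A cis-dihydrobenzofuran bromide F4. n-BuLi at −78 °C should turn F4 into the aryllithium F5, which adds to 9 to give the carbinol F6. Oxidation should give the ketone F7, hydrazine the hydrazone F8, and MnO2 the diazo compound F9. A second insertion with the same catalyst would then give 15.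

**Step 8.** The most likely failure is incomplete condensation at carbonyl groups shielded by two ortho benzyloxy groups. The reaction may stall at the mono-hydrazone or drift to azines on long heating.

The fallback sets out from 12 and returns at 14. Condensation with 1,2-bis(tert-butyldimethylsilyl)hydrazine under Sc(OTf)3 catalysis, driven by Si–O bond formation, should give the bis(N-silylhydrazone) F10. Oxidation of F10 with PhIF2 and 2-chloropyridine in CH2Cl2 should give bis(diazo) compound 14 directly, which is treated with the rhodium catalyst as in step 9.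

**Step 10.** The most likely failures are re-alkylation of the freed resorcinol-type rings by 4-methoxybenzyl cations, capture of the ring-opened C2 cation by the scavenger before it recloses, partial loss of the silyl ether giving mixtures, and elimination from the ring-opened cation, which would erase C3.

The fallback accepts the desilylation and sets out from 15, returning at 18. Aqueous CF3CO2H with excess 1,3-dimethoxybenzene as trap, followed by K2CO3/MeOH to cleave any trifluoroacetate, should remove PMB and silyl groups and epimerise both C2 centres to give the triol F11. MeI/K2CO3 in acetone should then methylate only the two phenols of F11 to give 18.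

**Step 15.** The most likely failure is hydrobromination or cationic oligomerisation of the electron-rich stilbene under the Lewis acid, together with incomplete cleavage of seven ethers.

The fallback moves the demethylation ahead of the olefination and sets out from 19, returning at 22. BBr3 on 19, where no alkene is present, should give the hexaphenol aldehyde F12. Silylation with t-BuMe2SiCl and imidazole should give the hexakis(silyl ether) aldehyde F13. Horner–Wadsworth–Emmons reaction of F13 with the known reagent diethyl 4-[(tert-butyldimethylsilyl)oxy]benzylphosphonate (CCOP(=O)(Cc1ccc(O[Si](C)(C)C(C)(C)C)cc1)OCC) and NaH in THF should give the heptakis(silyl ether) stilbene F14. n-Bu4NF buffered with AcOH should then release 22 under non-acidic conditions.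

## Further compounds

F1 | step 9 | {4-bromo-3,5-bis[(4-methoxybenzyl)oxy]phenyl}{2,6-bis[(4-methoxybenzyl)oxy]-4-{[(triisopropylsilyl)oxy]methyl}phenyl}methanone | CC(C)[Si](C(C)C)(C(C)C)OCc1cc(OCc2ccc(OC)cc2)c(C(=O)c2cc(OCc3ccc(OC)cc3)c(Br)c(OCc3ccc(OC)cc3)c2)c(OCc2ccc(OC)cc2)c1
F2 | step 9 | hydrazone of F1 | CC(C)[Si](C(C)C)(C(C)C)OCc1cc(OCc2ccc(OC)cc2)c(C(=NN)c2cc(OCc3ccc(OC)cc3)c(Br)c(OCc3ccc(OC)cc3)c2)c(OCc2ccc(OC)cc2)c1
F3 | step 9 | diazo compound from F2 | CC(C)[Si](C(C)C)(C(C)C)OCc1cc(OCc2ccc(OC)cc2)c(C(=[N+]=[N-])c2cc(OCc3ccc(OC)cc3)c(Br)c(OCc3ccc(OC)cc3)c2)c(OCc2ccc(OC)cc2)c1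
F4 | step 9 | (2R,3S)-3-{4-bromo-3,5-bis[(4-methoxybenzyl)oxy]phenyl}-4-[(4-methoxybenzyl)oxy]-2-(4-methoxyphenyl)-6-{[(triisopropylsilyl)oxy]methyl}-2,3-dihydrobenzofuran (cis) | CC(C)[Si](C(C)C)(C(C)C)OCc1cc(OCc2ccc(OC)cc2)c2c(c1)O[C@@H](c1ccc(OC)cc1)[C@H]2c1cc(OCc2ccc(OC)cc2)c(Br)c(OCc2ccc(OC)cc2)c1
F5 | step 9 | aryllithium from F4 (lithium in place of bromine) | CC(C)[Si](C(C)C)(C(C)C)OCc1cc(OCc2ccc(OC)cc2)c2c(c1)O[C@@H](c1ccc(OC)cc1)[C@H]2c1cc(OCc2ccc(OC)cc2)c([Li])c(OCc2ccc(OC)cc2)c1
F6 | step 9 | (3,5-dimethoxyphenyl)(aryl)methanol from F5 and 9 (carbinol epimers) | CC(C)[Si](C(C)C)(C(C)C)OCc1cc(OCc2ccc(OC)cc2)c2c(c1)O[C@@H](c1ccc(OC)cc1)[C@H]2c1cc(OCc2ccc(OC)cc2)c(C(O)c2cc(OC)cc(OC)c2)c(OCc2ccc(OC)cc2)c1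
F7 | step 9 | ketone from F6 | CC(C)[Si](C(C)C)(C(C)C)OCc1cc(OCc2ccc(OC)cc2)c2c(c1)O[C@@H](c1ccc(OC)cc1)[C@H]2c1cc(OCc2ccc(OC)cc2)c(C(=O)c2cc(OC)cc(OC)c2)c(OCc2ccc(OC)cc2)c1
F8 | step 9 | hydrazone of F7 | CC(C)[Si](C(C)C)(C(C)C)OCc1cc(OCc2ccc(OC)cc2)c2c(c1)O[C@@H](c1ccc(OC)cc1)[C@H]2c1cc(OCc2ccc(OC)cc2)c(C(=NN)c2cc(OC)cc(OC)c2)c(OCc2ccc(OC)cc2)c1
F9 | step 9 | diazo compound from F8 | CC(C)[Si](C(C)C)(C(C)C)OCc1cc(OCc2ccc(OC)cc2)c2c(c1)O[C@@H](c1ccc(OC)cc1)[C@H]2c1cc(OCc2ccc(OC)cc2)c(C(=[N+]=[N-])c2cc(OC)cc(OC)c2)c(OCc2ccc(OC)cc2)c1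
F10 | step 8 | bis(N-tert-butyldimethylsilylhydrazone) of 12 | CC(C)[Si](C(C)C)(C(C)C)OCc1cc(OCc2ccc(OC)cc2)c(C(=NN[Si](C)(C)C(C)(C)C)c2cc(OCc3ccc(OC)cc3)c(C(=NN[Si](C)(C)C(C)(C)C)c3cc(OC)cc(OC)c3)c(OCc3ccc(OC)cc3)c2)c(OCc2ccc(OC)cc2)c1
F11 | step 10 | (2S,3S)-3-[(2S,3S)-3-(3,5-dimethoxyphenyl)-4-hydroxy-2-(4-methoxyphenyl)-2,3-dihydrobenzofuran-6-yl]-6-(hydroxymethyl)-2-(4-methoxyphenyl)-2,3-dihydrobenzofuran-4-ol | OCc1cc(O)c2c(c1)O[C@H](c1ccc(OC)cc1)[C@H]2c1cc(O)c2c(c1)O[C@H](c1ccc(OC)cc1)[C@H]2c1cc(OC)cc(OC)c1
F12 | step 15 | (2S,3S)-3-[(2S,3S)-3-(3,5-dihydroxyphenyl)-4-hydroxy-2-(4-hydroxyphenyl)-2,3-dihydrobenzofuran-6-yl]-4-hydroxy-2-(4-hydroxyphenyl)-2,3-dihydrobenzofuran-6-carbaldehyde | O=Cc1cc(O)c2c(c1)O[C@H](c1ccc(O)cc1)[C@H]2c1cc(O)c2c(c1)O[C@H](c1ccc(O)cc1)[C@H]2c1cc(O)cc(O)c1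
F13 | step 15 | hexakis(tert-butyldimethylsilyl) ether of F12 | O=Cc1cc(O[Si](C)(C)C(C)(C)C)c2c(c1)O[C@H](c1ccc(O[Si](C)(C)C(C)(C)C)cc1)[C@H]2c1cc(O[Si](C)(C)C(C)(C)C)c2c(c1)O[C@H](c1ccc(O[Si](C)(C)C(C)(C)C)cc1)[C@H]2c1cc(O[Si](C)(C)C(C)(C)C)cc(O[Si](C)(C)C(C)(C)C)c1
F14 | step 15 | heptakis(tert-butyldimethylsilyl) ether of 22 | CC(C)(C)[Si](C)(C)Oc1ccc(/C=C/c2cc(O[Si](C)(C)C(C)(C)C)c3c(c2)O[C@H](c2ccc(O[Si](C)(C)C(C)(C)C)cc2)[C@H]3c2cc(O[Si](C)(C)C(C)(C)C)c3c(c2)O[C@H](c2ccc(O[Si](C)(C)C(C)(C)C)cc2)[C@H]3c2cc(O[Si](C)(C)C(C)(C)C)cc(O[Si](C)(C)C(C)(C)C)c2)cc1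
A1 | alternative 1 | 22 acetylated at the stilbene 4-hydroxyl (target mono-acetate) | CC(=O)Oc1ccc(/C=C/c2cc(O)c3c(c2)O[C@H](c2ccc(O)cc2)[C@H]3c2cc(O)c3c(c2)O[C@H](c2ccc(O)cc2)[C@H]3c2cc(O)cc(O)c2)cc1
A2 | alternative 1 | resveratrol, (E)-5-(4-hydroxystyryl)benzene-1,3-diol | Oc1ccc(/C=C/c2cc(O)cc(O)c2)cc1
A3 | alternative 1 | 4-{(E)-2-[(2S,3S)-3-(3,5-dihydroxyphenyl)-4-hydroxy-2-(4-hydroxyphenyl)-2,3-dihydrobenzofuran-6-yl]vinyl}phenyl acetate | CC(=O)Oc1ccc(/C=C/c2cc(O)c3c(c2)O[C@H](c2ccc(O)cc2)[C@H]3c2cc(O)cc(O)c2)cc1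
A4 | alternative 2 | ethyl (2S,3S)-4-acetoxy-3-(3,5-dimethoxyphenyl)-2-(4-methoxyphenyl)-2,3-dihydrobenzofuran-6-carboxylate | CCOC(=O)c1cc(OC(C)=O)c2c(c1)O[C@H](c1ccc(OC)cc1)[C@H]2c1cc(OC)cc(OC)c1
A5 | alternative 2 | (E)-4-[(2S,3R)-3-(3,5-dimethoxyphenyl)-2-(4-methoxyphenyl)-2,3-dihydrofuran-5-yl]-3-(ethoxycarbonyl)but-3-enoic acid | CCOC(=O)/C(CC(=O)O)=C/C1=C[C@H](c2cc(OC)cc(OC)c2)[C@@H](c2ccc(OC)cc2)O1
A6 | alternative 2 | (2S,3R)-3-(3,5-dimethoxyphenyl)-2-(4-methoxyphenyl)-2,3-dihydrofuran-5-carbaldehyde (trans) | O=CC1=C[C@H](c2cc(OC)cc(OC)c2)[C@@H](c2ccc(OC)cc2)O1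
A7 | alternative 3 | methyl (2S,3S)-6-bromo-4-methoxy-2-(4-methoxyphenyl)-2,3-dihydrobenzofuran-3-carboxylate (trans) | Brc1cc(OC)c2c(c1)O[C@H](c1ccc(OC)cc1)[C@H]2C(=O)OC
A8 | alternative 3 | (2S)-7-bromo-5-methoxy-2-(4-methoxyphenyl)chroman-4-one | COc1ccc([C@@H]2CC(=O)c3c(OC)cc(Br)cc3O2)cc1
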